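Watch the feed. X is dosed into a flask holding Q, and if the proposed steps are right, each Q becomes one L, which then goes on turning X into Z.

| flask | X | Q | remark | time |
|---|---|---|---|---|
| eta | 20 mM (fed, over 2.0 d) | 31 µM | run made earlier |  |
| epsilon | 20 mM (fed, over 2.0 d) | 46 µM | run made earlier |  |
| delta | 10 mM (fed, over 2.0 d) | 62 µM | run made earlier |  |
| flask | 20 mM (fed, over 2.0 d) | 62 µM |  | 50 h |

| run | time / h | Z / % | X / % |
|---|---|---|---|
| eta | 6.00 | 0.6 | 13.4 |
| eta | 12.0 | 0.3 | 24.3 |
| eta | 15.0 | 0.9 | 30.7 |
| eta | 25.0 | 1.4 | 50.5 |
| eta | 30.0 | 3.8 | 58.4 |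
| eta | 40.0 | 9.6 | 73.6 |
| epsilon | 2.00 | 0.8 | 3.4 |
| epsilon | 6.00 | 0.6 | 12.3 |
| epsilon | 12.0 | 0.6 | 24.5 |
| epsilon | 15.0 | 0.6 | 30.2 |
| epsilon | 25.0 | 2.5 | 48.8 |
| epsilon | 30.0 | 5.9 | 56.1 |
| epsilon | 40.0 | 13.0 | 69.9 |
| delta | 8.00 | 0 | 15.4 |
| delta | 15.0 | 0.6 | 31.6 |
| delta | 25.0 | 3.2 | 49.6 |
| delta | 30.0 | 5.1 | 58.3 |
| delta | 40.0 | 12.8 | 70.6 |

(readings scatter by 0.5 percentage points)

- what may be going on: X + Q -> L + Z; X + L -> Z + L
- percentages count the whole charge, also what has not yet gone in
- the reaction counts as stopped when no species that holds the X changes by six tenths of a point or more over the second half of the time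

* the state of affairs at 50 h: stopped, and by what, or still going (it is still moving / no working catalyst is left / forward and back rates have come level / all of X has reacted)
* Z at 50 h, in percent of the X charged
* amount of Z if the flask were left three thousand times as long, in percent of the X charged

The bench rule for a dosed flask is that what has gone in is still there as X. It serves early on, since the eta run at 6.00 h had 12.5% fed and showed 13.4% as X, but by 40.0 h it had 83.3% fed and showed 73.6%.

To find that border, divide Z gained by X fed over the same span, so that the clock drops out: this take-up reads 0.341 over the last span of the epsilon run, a reading with the scatter of its two values. Below 1, X piles up, which is the accumulation of the dosed reagent; at 1, the flask consumes X as fast as it is fed.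

The flask has the X charge of epsilon, and I scale by Q, taking [L] to follow the Q charged, which gives a take-up of 0.459 and Z of 17.5% at 40.0 h. If Z went on gaining at that pace until 50 h, a little past the end of the feed, it would stand at 27.1%, and at the pace of the feed itself, 38.4%. Even the slower pace gains 9.6 percentage points over those hours, so my reckoning says the flask is still going.

The forecast says it is still moving, with Z at 30% (26% to 34%) and 100% (85% to 100%) at the long time: “so the reaction is still moving”.

The flask gives 31.3% of Z at 50 h: it is still moving, with 100% at the long time.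

    X + Q → L + Z (k = 0.00170 /M/s)
    X + L → Z + L, rate k2*[L]*[X] (k = 0.0980 /M/s)

In the flask, X stood at 71.5% when the feed ended at 48.0 h and at 68.7% at 50.0 h. A neighbour flask, the same but with 0.15 mM of Q, gets a reckoned take-up of 1.11 when the epsilon reading is scaled by Q, which is above 1, and at 50.0 h that neighbour holds 56.3% of Z against 43.7% of X.

The data come from a simulation for substances that don't exist, and the scatter is random.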